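# Proposed synthesis of EANPDB:ANNO_00166 from myo-inositol by sulfoxonium-ylide methylene transfer to a protected inosose

## Analysis of the target

The target 23 is a single cyclohexene ring of seven carbons with four contiguous stereocentres. In the numbering used here C1 is the fully substituted carbinol carbon, C7 its benzoyloxymethyl carbon, C2 and C3 carry the acetates, C4=C5 is the alkene and C6 is the secondary carbinol. With this numbering the descriptors are 1S, 2R, 3S, 6S. O-1 is cis to both O-2 and O-6, and O-3 is trans to O-2.

The molecule holds three esters of two kinds next to two free hydroxyls, so any alkoxide at O-1 or O-6 invites acetyl or benzoyl migration. The C3 acetate and the C6 hydroxyl are allylic, and the ring is two eliminations away from an arene.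

The difficulty lies in three places: the quaternary carbinol C1 between two oxygenated stereocentres, the sorting of six oxygens into three different states, and an alkene that must never sit beta,gamma to a carbonyl group.

The strategy rests on one observation. If C4 and C5 carried equatorial oxygens, the ring would be a chair with five equatorial C–O bonds and an axial O-1, which is the pattern of myo-inositol. The mapping (1D numbering of the inositol) is: C1 = D-2 (the axial carbon), C6 = D-1, C2 = D-3, C3 = D-4, C4 = D-5, C5 = D-6. C2, C3 and C6 are therefore taken unchanged from the pool. Only the C1–C7 bond, with the configuration at C1, and the C4=C5 unsaturation have to be made.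

## Retrosynthetic reasoning

**O-6 unmasking.** The target 23 is traced back to its O-6 silyl ether 22. A free O-6 would compete in acetylation and in the diol-to-alkene step, so it stays masked to the end under a group that comes off without base.

**C4=C5 alkene.** The alkene of 22 is traced back to the trans-diequatorial 4,5-diol 21, so the two C–O bonds at C4 and C5 are the ones cut. The unsaturation is placed late because, earlier, it would lie beta,gamma to the C1 ketone that the key step needs. The forward reaction must remove two vicinal hydroxyls from a locked chair without touching the esters.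

**Sorting of the oxygens.** Diol 21 comes from dibenzyl ether 20 by hydrogenolysis, 20 from triol 19 by acetylation of the two secondary hydroxyls, and 19 from bis(4-methoxybenzyl) ether 18 by oxidative ether cleavage. The two ether types are chosen so that O-2/O-3 are released first and acylated, and O-4/O-5 are released afterwards without an alkene being present during hydrogenolysis.

**C7–O bond.** Hydroxy benzoate 18 is opened to spiro-oxirane 16 and benzoic acid 17. Attack at the unsubstituted oxirane carbon C7 gives the benzoate and the free tertiary hydroxyl at once, with no change at C1.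

**C1–C7 bond (key disconnection).** Oxirane 16 is cut at C1–C7 and C7–O to inosose 12 and the ylide 14, which is made from salt 13. This is the only skeletal bond the route has to form. It is cut here because the ketone precursor is a meso-derived, conformationally locked ring in which the reagent, not a chiral controller, decides the new centre. The forward reaction must put C7 equatorial and the oxygen axial.

**Ketone.** Inosose 12 comes from alcohol 11 by oxidation of the single free, axial hydroxyl. Alcohol 11 comes from diol 10 by silylation of the equatorial O-1 in preference to the axial O-2.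

**Differentiation of the hydroxyls.** Diol 10 is traced back through ketal 9 and diol 7 to dibenzyl ether 6, then to disiloxane 5 and to tetrol 4. The cyclic disiloxane picks O-3/O-4 out of four free hydroxyls, so O-5/O-6 can be benzylated, after which O-3/O-4 receive the oxidatively removable ethers.

**Desymmetrisation.** Tetrol 4 is cut at the ketal to meso myo-inositol 3 and acetal 2, which is made from camphor 1. The chiral ketone selects one of the two enantiotopic cis-diols of 3 and so fixes the absolute configuration of the whole route in the second step.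

## Alternatives that were turned down

**Alternative 1:** The ring is opened at C3–C4 to a chain ending in a C3 aldehyde and a (Z)-iodoalkene at C4=C5. In the forward sense a chromium-mediated, nickel-catalysed alkenyl addition (Nozaki–Hiyama–Kishi) closes the six-membered ring and gives allylic alcohol A1.
- For: the cis-alkene arrives with the ring closure. O-1 and O-6 are already tied up as an acetonide, and the C7 benzoate and C2 acetate are in place and tolerate organochromium species. After A1 only acetylation of O-3 and acetal hydrolysis remain, two steps where the chosen route needs six after its key step. On this point the alternative is clearly stronger.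
- Against: C3 is created during ring closure from a flexible chain and must come out trans to the C2 acetate with no rigid element to enforce it. The open-chain precursor of A1 is an alpha-acetoxy aldehyde next to a fully substituted acetal carbon and is prone to epimerisation and loss of acetate. That precursor, with the quaternary C1, C2, C6 and the iodoalkene, must itself be assembled over many steps from a branched sugar, so the quaternary-centre problem is only moved earlier. Stoichiometric chromium is also needed.
- Comparison: the chosen route takes three stereocentres untouched from 3 and sets the fourth under thermodynamic control in a locked chair. It reaches its key-step precursor 12 by routine protecting-group chemistry.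

**Alternative 2:** The C1–C6 bond is cut and a C4–O bond re-formed. The silyl ketene acetal of a pentose-derived delta-lactone carrying a (Z)-2-alkoxyvinyl group undergoes a ring-contracting Ireland–Claisen rearrangement to cyclohexene carboxylic acid A2.
- For: one pericyclic step forges the quaternary carbon, the carbocycle and the C4=C5 alkene. The bicyclic geometry imposes a boat-like transition state, so the relation of C1 to C6 is predictable in principle. The alkene needs no dideoxygenation. In skeletal economy this is stronger than the chosen route.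
- Against: the lactone enolate sits alpha to an ether oxygen with an alkoxy group in the beta position, so beta-elimination competes with silylation. Both C1 and C6 depend on enol-ether geometry and one transition state. A2 holds C7 as a carboxylic acid that must be reduced next to a hindered tertiary ether. A tertiary and a secondary 4-methoxybenzyl ether and two methoxymethyl ethers must then be exchanged for two acetates and one benzoate with O-1 and O-6 free. The acid needed for the acetal-type ethers threatens the allylic positions. Five to six steps follow the key step, so the whole is not shorter.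
- Comparison: in the chosen route one bond and one stereocentre depend on the key step, and C7 arrives at the alcohol oxidation level and is acylated in the next operation.

**Alternative 3:** The C5–O and C6–O bonds are cut. The symmetric para-quinol A4 is epoxidised on one of its two enantiotopic enone alkenes, syn to the tertiary hydroxyl, by a chiral peroxide-delivering catalyst to give A3. A Wharton transposition then gives dienediol A5 with the C6 carbinol and the C4=C5 alkene.
- For: this is by far the shortest plan. A4 is one or two steps from a simple phenol and already holds all seven carbons. C1 and C6 are set in one catalytic step, so absolute configuration does not depend on an auxiliary that is later discarded. On step count and on catalytic stereocontrol it is stronger.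
- Against: the catalyst must choose between two enantiotopic alkenes while the free hydroxyl directs to the syn face. That group selection on a quinol is not a transformation of the reliability of the steps in the chosen route. A3 is a reactive enone, and A5 is a cyclohexadiene cis-diol one dehydration away from an arene. The trans C2/C3 diacetoxy unit must still be installed on one alkene of a conjugated diene with control of site and face. O-1, O-2 and O-6 must then be told apart for acylation, and nothing in A5 distinguishes O-2 from O-6 except position.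
- Comparison: the chosen route is much longer, but every oxygen is addressed individually from the start. No step has to select among near-equivalent hydroxyls or alkenes.

Key step: step 10

**Assumptions (remarks on the chemistry).**
- The route is written for the camphor enantiomer that gives the 1D-1,2-O-ketal 4.
- The configuration at the spiro ketal carbon of 4 is not specified. That carbon is removed again in step 7 and has no bearing on the route.

## Route

Step 1
Reactants: 1 camphor
Product: 2 2,2-dimethoxy-1,7,7-trimethylbicyclo[2.2.1]heptane (camphor dimethyl acetal)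
Conditions: HC(OMe)3, MeOH, TsOH·H2O (cat.), rt
Reagents that add atoms: trimethyl orthoformate, COC(OC)OC
Why: Acid-catalysed acetalisation with an orthoester as water scavenger; the two stereocentres of the bornane skeleton are not involved.

Step 2
Reactants: 3 myo-inositol; 2 camphor dimethyl acetal (whichever enantiomer delivers the 1D-1,2-O-ketal)
Product: 4 1D-1,2-O-(1,7,7-trimethylbicyclo[2.2.1]heptan-2-ylidene)-myo-inositol (below: bornylidene ketal)
Conditions: H2SO4 (cat.), DMSO, 70 °C; Et3N; then TsOH·H2O (cat.), CHCl3–MeOH–H2O, rt, collection of the solid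
Reagents that add atoms: camphor dimethyl acetal 2, COC1(OC)CC2CCC1(C)C2(C)C
Why: Transketalisation engages the cis-diols of 3 (O-1/O-2 and O-2/O-3, which are enantiotopic); the second, equilibrating acid treatment should cleave the labile trans-ketals and funnel the monoketal diastereomers into the least soluble one, which is the 1D-1,2-isomer when the appropriate camphor enantiomer is used; no inositol stereocentre is changed.

Step 3
Reactants: 4 bornylidene ketal tetrol
Product: 5 1D-1,2-O-bornylidene-3,4-O-(1,1,3,3-tetraisopropyldisiloxane-1,3-diyl)-myo-inositol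
Conditions: TIPDSCl2 (1.05 equiv), pyridine, −20 °C to rt
Reagents that add atoms: 1,3-dichloro-1,1,3,3-tetraisopropyldisiloxane, CC(C)[Si](Cl)(C(C)C)O[Si](Cl)(C(C)C)C(C)C
Why: Regioselective silylation: the equatorial O-3 next to the axial ketal oxygen is the most nucleophilic hydroxyl, and the second Si–Cl end then closes onto the neighbouring trans O-4, leaving the 5,6-diol free.

Step 4
Reactants: 5 disiloxane diol
Product: 6 1D-5,6-di-O-benzyl-1,2-O-bornylidene-3,4-O-(1,1,3,3-tetraisopropyldisiloxane-1,3-diyl)-myo-inositol
Conditions: 2-benzyloxy-1-methylpyridinium triflate (4 equiv), MgO, PhCF3, 85 °C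
Reagents that add atoms: 2-benzyloxy-1-methylpyridinium trifluoromethanesulfonate, C[n+]1ccccc1OCc1ccccc1.[O-]S(=O)(=O)C(F)(F)F
Why: Benzyl transfer under neutral conditions from a thermally ionising pyridinium salt; it avoids the alkoxides of a Williamson etherification, which would open or shift the disiloxane, and MgO buffers the acid so the ketal is kept.

Step 5
Reactants: 6 dibenzyl disiloxane
Product: 7 1D-5,6-di-O-benzyl-1,2-O-bornylidene-myo-inositol
Conditions: Bu4NF (2.2 equiv), THF, 0 °C
Reagents that add atoms: none
Why: Fluoride cleavage of both Si–O bonds; benzyl ethers and the ketal are inert to fluoride.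

Step 6
Reactants: 7 3,4-diol; 8 4-methoxybenzyl chloride
Product: 9 1D-5,6-di-O-benzyl-1,2-O-bornylidene-3,4-di-O-(4-methoxybenzyl)-myo-inositol
Conditions: NaH, Bu4NI (cat.), DMF, 0 °C to rt
Reagents that add atoms: 4-methoxybenzyl chloride 8, COc1ccc(CCl)cc1
Why: Williamson etherification of the two remaining hydroxyls; no base-labile group is left in the molecule.

Step 7
Reactants: 9 fully protected ketal
Product: 10 1D-5,6-di-O-benzyl-3,4-di-O-(4-methoxybenzyl)-myo-inositol
Conditions: HCl (0.1 M), MeOH–CH2Cl2 (3:1), rt
Reagents that add atoms: none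
Why: Acid-catalysed transketalisation to methanol releases the cis-1,2-diol and returns the auxiliary as 2; benzyl and 4-methoxybenzyl ethers tolerate dilute methanolic acid at room temperature.

Step 8
Reactants: 10 1,2-diol
Product: 11 1D-5,6-di-O-benzyl-1-O-(tert-butyldiphenylsilyl)-3,4-di-O-(4-methoxybenzyl)-myo-inositol
Conditions: TBDPSCl (1.1 equiv), imidazole, DMF, −10 °C to rt
Reagents that add atoms: tert-butyl(chloro)diphenylsilane, CC(C)(C)[Si](Cl)(c1ccccc1)c1ccccc1
Why: Regioselective silylation: the equatorial O-1 of the axial/equatorial cis-diol is far more accessible to the bulky chlorosilane than the axial O-2, which is flanked on both sides.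

Step 9
Reactants: 11 axial alcohol
Product: 12 1D-5,6-di-O-benzyl-1-O-(tert-butyldiphenylsilyl)-3,4-di-O-(4-methoxybenzyl)-myo-inosose-2 (ketone at the former axial carbon, all five ether groups equatorial)
Conditions: Dess–Martin periodinane, NaHCO3, CH2Cl2, rt
Reagents that add atoms: none
Why: Dess–Martin oxidation of a hindered axial secondary alcohol; the buffered, non-basic medium should leave the two alpha stereocentres and the acid-sensitive ethers untouched.

Step 10
Reactants: 12 protected inosose; 13 trimethylsulfoxonium iodide
Product: 16 spiro-oxirane at C-2 of the inositol ring (target C1) with the oxirane oxygen axial (cis to O-1 and O-3) and the CH2 group (C7) equatorial; 5,6-di-O-benzyl, 1-O-TBDPS and 3,4-di-O-(4-methoxybenzyl) groups unchanged, via dimethylsulfoxonium methylide 14 (not isolated), via axial-alkoxide sulfoxonium betaine 15 (not isolated)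
Conditions: Me3S(O)I (1.5 equiv), NaH (1.4 equiv), DMSO, rt; then 12 in THF, rt to 45 °C
Reagents that add atoms: trimethylsulfoxonium iodide 13, C[S+](C)(C)=O.[I-]
Why: NaH deprotonates 13 to ylide 14, which adds to the C1 carbonyl of 12 to give betaine 15 and so forms the C1–C7 bond. Because 14 is a stabilised ylide the addition is reversible, so the betaine that carries the bulky CH2S(O)Me2 group equatorial and the alkoxide axial is the one that accumulates and reacts on. The axial alkoxide then displaces dimethyl sulfoxide from C7 in a 3-exo-tet closure that forms the oxirane. The closest known reaction type is the Corey–Chaykovsky epoxidation of conformationally fixed cyclohexanones with this ylide, which gives the equatorial C–C bond. The new stereocentre C1 is controlled by the substrate alone: five equatorial substituents lock the chair, and an axial oxygen is by geometry cis to O-2 and O-6 of the target. The step needs diastereoselectivity at C1 and chemoselectivity over enolisation. The ylide is a weak base and is used without excess hydride, and the beta-alkoxy groups of any enolate are equatorial and poorly aligned for elimination.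

Step 11
Reactants: 16 spiro-oxirane; 17 benzoic acid
Product: 18 1D-2-C-(benzoyloxymethyl)-5,6-di-O-benzyl-1-O-(tert-butyldiphenylsilyl)-3,4-di-O-(4-methoxybenzyl)-myo-inositol (axial tertiary hydroxyl)
Conditions: PhCO2H (4 equiv), PhCO2Cs (0.5 equiv), DMF, 90 °C
Reagents that add atoms: benzoic acid 17, O=C(O)c1ccccc1
Why: SN2 opening of the oxirane by benzoate at the only accessible carbon, C7; the excess acid protonates the tertiary alkoxide as it forms, which should suppress acyl and silyl migration, and C1 is not touched.

Step 12
Reactants: 18 hydroxy benzoate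
Product: 19 1D-2-C-(benzoyloxymethyl)-5,6-di-O-benzyl-1-O-(tert-butyldiphenylsilyl)-myo-inositol (free O-3, O-4 and tertiary hydroxyl)
Conditions: DDQ (2.6 equiv), CH2Cl2–pH 7 buffer (10:1), 0 °C to rt
Reagents that add atoms: none
Why: Oxidative cleavage of the electron-rich 4-methoxybenzyl ethers in the presence of benzyl ethers; the water in the medium should intercept the oxocarbenium ions before the neighbouring tertiary hydroxyl can close an anisylidene acetal.

Step 13
Reactants: 19 triol
Product: 20 1D-3,4-di-O-acetyl-2-C-(benzoyloxymethyl)-5,6-di-O-benzyl-1-O-(tert-butyldiphenylsilyl)-myo-inositol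
Conditions: Ac2O, pyridine, DMAP (cat.), 0 °C to rt
Reagents that add atoms: acetic anhydride, CC(=O)OC(C)=O
Why: Acetylation of the two secondary hydroxyls; the tertiary hydroxyl, flanked by three substituted carbons, should not react under these mild conditions.

Step 14
Reactants: 20 diacetate
Product: 21 1D-3,4-di-O-acetyl-2-C-(benzoyloxymethyl)-1-O-(tert-butyldiphenylsilyl)-myo-inositol (free trans-5,6-diol)
Conditions: H2 (1 atm), 10% Pd/C, EtOAc, rt
Reagents that add atoms: none
Why: Hydrogenolysis of the two benzyl ethers; the benzoate has no benzylic C–O bond, and the neutral aprotic medium should prevent acetyl migration to the new hydroxyls.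

Step 15
Reactants: 21 trans-diequatorial diol
Product: 22 [2,3-diacetoxy-6-(tert-butyldiphenylsilyloxy)-1-hydroxycyclohex-4-en-1-yl]methyl benzoate, configured as 23 (the O-6 silyl ether of the target)
Conditions: PPh3 (4 equiv), imidazole (4 equiv), I2 (3 equiv), toluene, 110 °C
Reagents that add atoms: none
Why: Garegg–Samuelsson olefination: both hydroxyls are activated by the iodophosphonium reagent and lost by iodide-induced reductive elimination, a sequence that operates on trans-diequatorial diols in locked chairs; the locked ring keeps the C3 acetate from reaching the anti arrangement needed for neighbouring-group participation, and the tertiary hydroxyl is too hindered to be activated.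

Step 16
Reactants: 22 silyl ether
Product: 23 [(1S,2R,3S,6S)-2,3-diacetoxy-1,6-dihydroxycyclohex-4-en-1-yl]methyl benzoate (target; numbering of this text)
Conditions: HF·pyridine, pyridine–THF, 0 °C to rt
Reagents that add atoms: none
Why: Fluoride-mediated desilylation under acidic, non-basic conditions, so that no alkoxide is formed at O-6 and the acetates and the benzoate should stay where they are.

## Compound list

1 | 1,7,7-trimethylbicyclo[2.2.1]heptan-2-one, camphor (one enantiomer; the SMILES omit its stereocentres throughout) | O=C1CC2CCC1(C)C2(C)C | starting material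
2 | 2,2-dimethoxy-1,7,7-trimethylbicyclo[2.2.1]heptane | COC1(OC)CC2CCC1(C)C2(C)C | intermediate
3 | myo-inositol | O[C@@H]1[C@H](O)[C@H](O)[C@@H](O)[C@H](O)[C@H]1O | starting material
4 | 1D-1,2-O-(1,7,7-trimethylbicyclo[2.2.1]heptan-2-ylidene)-myo-inositol | O[C@H]1[C@H](O)[C@@H](O)[C@@H]2OC3(CC4CCC3(C)C4(C)C)O[C@@H]2[C@@H]1O | intermediate
5 | 1D-1,2-O-bornylidene-3,4-O-(1,1,3,3-tetraisopropyldisiloxane-1,3-diyl)-myo-inositol | CC(C)[Si]1(C(C)C)O[Si](C(C)C)(C(C)C)O[C@H]2[C@H](O)[C@@H](O)[C@@H]3OC4(CC5CCC4(C)C5(C)C)O[C@@H]3[C@@H]2O1 | intermediate
6 | 1D-5,6-di-O-benzyl-1,2-O-bornylidene-3,4-O-(1,1,3,3-tetraisopropyldisiloxane-1,3-diyl)-myo-inositol | CC(C)[Si]1(C(C)C)O[Si](C(C)C)(C(C)C)O[C@H]2[C@H](OCc6ccccc6)[C@@H](OCc6ccccc6)[C@@H]3OC4(CC5CCC4(C)C5(C)C)O[C@@H]3[C@@H]2O1 | intermediate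
7 | 1D-5,6-di-O-benzyl-1,2-O-bornylidene-myo-inositol | O[C@H]1[C@H](OCc2ccccc2)[C@@H](OCc2ccccc2)[C@@H]2OC3(CC4CCC3(C)C4(C)C)O[C@@H]2[C@@H]1O | intermediate
8 | 4-methoxybenzyl chloride | COc1ccc(CCl)cc1 | starting material
9 | 1D-5,6-di-O-benzyl-1,2-O-bornylidene-3,4-di-O-(4-methoxybenzyl)-myo-inositol | COc1ccc(CO[C@H]2[C@H](OCc3ccccc3)[C@@H](OCc3ccccc3)[C@@H]3OC4(CC5CCC4(C)C5(C)C)O[C@@H]3[C@@H]2OCc2ccc(OC)cc2)cc1 | intermediate
10 | 1D-5,6-di-O-benzyl-3,4-di-O-(4-methoxybenzyl)-myo-inositol | COc1ccc(CO[C@H]2[C@H](OCc3ccccc3)[C@@H](OCc3ccccc3)[C@H](O)[C@H](O)[C@@H]2OCc2ccc(OC)cc2)cc1 | intermediate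
11 | 1D-5,6-di-O-benzyl-1-O-(tert-butyldiphenylsilyl)-3,4-di-O-(4-methoxybenzyl)-myo-inositol | COc1ccc(CO[C@H]2[C@H](OCc3ccccc3)[C@@H](OCc3ccccc3)[C@H](O[Si](C(C)(C)C)(c3ccccc3)c3ccccc3)[C@H](O)[C@@H]2OCc2ccc(OC)cc2)cc1 | intermediate
12 | 1D-5,6-di-O-benzyl-1-O-(tert-butyldiphenylsilyl)-3,4-di-O-(4-methoxybenzyl)-myo-inosose-2 | COc1ccc(CO[C@H]2[C@H](OCc3ccccc3)[C@@H](OCc3ccccc3)[C@H](O[Si](C(C)(C)C)(c3ccccc3)c3ccccc3)C(=O)[C@@H]2OCc2ccc(OC)cc2)cc1 | intermediate
13 | trimethylsulfoxonium iodide | C[S+](C)(C)=O.[I-] | starting material
14 | dimethylsulfoxonium methylide | [CH2-][S+](C)(C)=O | intermediate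
15 | betaine from 12 and 14: axial alkoxide at the former carbonyl carbon, equatorial CH2–S(O)Me2 group | COc1ccc(CO[C@H]2[C@H](OCc3ccccc3)[C@@H](OCc3ccccc3)[C@H](O[Si](C(C)(C)C)(c3ccccc3)c3ccccc3)[C@@]([O-])(C[S+](C)(C)=O)[C@@H]2OCc2ccc(OC)cc2)cc1 | intermediate
16 | spiro-oxirane at inositol C-2 (target C1), oxygen axial, CH2 (C7) equatorial; 5,6-di-O-benzyl, 1-O-TBDPS, 3,4-di-O-(4-methoxybenzyl) | COc1ccc(CO[C@H]2[C@H](OCc3ccccc3)[C@@H](OCc3ccccc3)[C@H](O[Si](C(C)(C)C)(c3ccccc3)c3ccccc3)[C@@]3(CO3)[C@@H]2OCc2ccc(OC)cc2)cc1 | intermediate
17 | benzoic acid | O=C(O)c1ccccc1 | starting material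
18 | 1D-2-C-(benzoyloxymethyl)-5,6-di-O-benzyl-1-O-(tert-butyldiphenylsilyl)-3,4-di-O-(4-methoxybenzyl)-myo-inositol | COc1ccc(CO[C@H]2[C@H](OCc3ccccc3)[C@@H](OCc3ccccc3)[C@H](O[Si](C(C)(C)C)(c3ccccc3)c3ccccc3)[C@@](O)(COC(=O)c3ccccc3)[C@@H]2OCc2ccc(OC)cc2)cc1 | intermediate
19 | 1D-2-C-(benzoyloxymethyl)-5,6-di-O-benzyl-1-O-(tert-butyldiphenylsilyl)-myo-inositol | O[C@H]1[C@H](OCc2ccccc2)[C@@H](OCc2ccccc2)[C@H](O[Si](C(C)(C)C)(c2ccccc2)c2ccccc2)[C@@](O)(COC(=O)c2ccccc2)[C@@H]1O | intermediate
20 | 1D-3,4-di-O-acetyl-2-C-(benzoyloxymethyl)-5,6-di-O-benzyl-1-O-(tert-butyldiphenylsilyl)-myo-inositol | CC(=O)O[C@H]1[C@H](OCc2ccccc2)[C@@H](OCc2ccccc2)[C@H](O[Si](C(C)(C)C)(c2ccccc2)c2ccccc2)[C@@](O)(COC(=O)c2ccccc2)[C@@H]1OC(C)=O | intermediate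
21 | 1D-3,4-di-O-acetyl-2-C-(benzoyloxymethyl)-1-O-(tert-butyldiphenylsilyl)-myo-inositol | CC(=O)O[C@H]1[C@H](O)[C@@H](O)[C@H](O[Si](C(C)(C)C)(c2ccccc2)c2ccccc2)[C@@](O)(COC(=O)c2ccccc2)[C@@H]1OC(C)=O | intermediate
22 | [2,3-diacetoxy-6-(tert-butyldiphenylsilyloxy)-1-hydroxycyclohex-4-en-1-yl]methyl benzoate, configured as 23 | CC(=O)O[C@H]1C=C[C@H](O[Si](C(C)(C)C)(c2ccccc2)c2ccccc2)[C@@](O)(COC(=O)c2ccccc2)[C@@H]1OC(C)=O | intermediate
23 | [(1S,2R,3S,6S)-2,3-diacetoxy-1,6-dihydroxycyclohex-4-en-1-yl]methyl benzoate | CC(=O)O[C@H]1C=C[C@H](O)[C@@](O)(COC(=O)c2ccccc2)[C@@H]1OC(C)=O | target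

## Step count and least certain steps

Total: 16 steps. Longest linear sequence: 16 steps (steps 1 to 16 from camphor 1; 15 steps from myo-inositol 3).

**Step 10 (key step).** Two things may go wrong. Facial selectivity may be poor if ring closure of the kinetically formed betaine outruns its reversal, which would place the oxygen equatorial. Enolisation of the alpha-alkoxy ketone may lead to beta-elimination or to silyl migration to the transient alkoxide.
Fallback, from 12: a bulky Grignard reagent, (isopropoxydimethylsilyl)methylmagnesium chloride with CeCl3 in THF at −78 °C, should add along the equatorial trajectory and give the axial tertiary carbinol F1. Tamao–Fleming oxidation (H2O2, KF, KHCO3, THF–MeOH) converts the C–Si bond into the hydroxymethyl diol F2. Benzoylation of the primary hydroxyl alone (BzCl, pyridine, −20 °C) gives 18, where the route is rejoined.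

**Step 15.** Activation of the diol may be misdirected. Possible processes are participation of the neighbouring acetate, acetyl migration under imidazole at 110 °C, slow reaction at the hydroxyl next to the bulky silyl ether, or dehydration at the tertiary hydroxyl.
Fallback, from 21: acylation of both hydroxyls with phenyl chlorothionoformate (DMAP, MeCN) gives the bis(O-phenyl thiocarbonate) F3. Radical elimination in the Barton–McCombie manner (Bu3SnH, AIBN, toluene, 100 °C) expels the second thiocarbonate from the first-formed carbon radical and gives 22 under neutral conditions.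

**Step 11.** Substitution at the hindered, neopentyl-type oxirane carbon may be slow. At the temperature then required, loss or migration of the silyl group and benzoyl migration become possible.
Fallback, from 16: the 4-methoxybenzyl ethers are cleaved first (DDQ, wet CH2Cl2) to give the epoxy diol F4. The freed hydroxyl next to the oxirane then binds Ti(OiPr)4, which should deliver benzoic acid 17 to the distal oxirane carbon C7 at room temperature in CH2Cl2. This gives triol 19 directly and also removes the acetal risk of step 12.

**Step 4.** Benzylation of two hindered hydroxyls may stop halfway, or traces of acid may cause the disiloxane to open or shift.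
Fallback, from 5, by an ester relay: benzoylation (BzCl, pyridine) gives the dibenzoate F5. Desilylation with Et3N·3HF gives the 3,4-diol F6. Acid-catalysed etherification with 4-methoxybenzyl trichloroacetimidate (TfOH cat.) gives the bis(4-methoxybenzyl) ether F7. Methanolysis (NaOMe, MeOH) gives the 5,6-diol F8. Williamson benzylation (NaH, BnBr, DMF), now with no silicon in the molecule, gives 9.

## Further compounds

F1 | step 10 | 1D-5,6-di-O-benzyl-1-O-(tert-butyldiphenylsilyl)-2-C-[(isopropoxydimethylsilyl)methyl]-3,4-di-O-(4-methoxybenzyl)-myo-inositol | COc1ccc(CO[C@H]2[C@H](OCc3ccccc3)[C@@H](OCc3ccccc3)[C@H](O[Si](C(C)(C)C)(c3ccccc3)c3ccccc3)[C@@](O)(C[Si](C)(C)OC(C)C)[C@@H]2OCc2ccc(OC)cc2)cc1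
F2 | step 10 | 1D-5,6-di-O-benzyl-1-O-(tert-butyldiphenylsilyl)-2-C-(hydroxymethyl)-3,4-di-O-(4-methoxybenzyl)-myo-inositol | COc1ccc(CO[C@H]2[C@H](OCc3ccccc3)[C@@H](OCc3ccccc3)[C@H](O[Si](C(C)(C)C)(c3ccccc3)c3ccccc3)[C@@](O)(CO)[C@@H]2OCc2ccc(OC)cc2)cc1
F3 | step 15 | 1D-3,4-di-O-acetyl-2-C-(benzoyloxymethyl)-1-O-(tert-butyldiphenylsilyl)-5,6-bis-O-(phenoxythiocarbonyl)-myo-inositol | CC(=O)O[C@H]1[C@H](OC(=S)Oc2ccccc2)[C@@H](OC(=S)Oc2ccccc2)[C@H](O[Si](C(C)(C)C)(c2ccccc2)c2ccccc2)[C@@](O)(COC(=O)c2ccccc2)[C@@H]1OC(C)=O
F4 | step 11 | spiro-oxirane 16 without its two 4-methoxybenzyl groups (free O-3 and O-4, oxirane oxygen axial) | O[C@H]1[C@H](OCc2ccccc2)[C@@H](OCc2ccccc2)[C@H](O[Si](C(C)(C)C)(c2ccccc2)c2ccccc2)[C@@]2(CO2)[C@@H]1O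
F5 | step 4 | 1D-5,6-di-O-benzoyl-1,2-O-bornylidene-3,4-O-(1,1,3,3-tetraisopropyldisiloxane-1,3-diyl)-myo-inositol | CC(C)[Si]1(C(C)C)O[Si](C(C)C)(C(C)C)O[C@H]2[C@H](OC(=O)c6ccccc6)[C@@H](OC(=O)c6ccccc6)[C@@H]3OC4(CC5CCC4(C)C5(C)C)O[C@@H]3[C@@H]2O1
F6 | step 4 | 1D-5,6-di-O-benzoyl-1,2-O-bornylidene-myo-inositol | O[C@H]1[C@H](OC(=O)c2ccccc2)[C@@H](OC(=O)c2ccccc2)[C@@H]2OC3(CC4CCC3(C)C4(C)C)O[C@@H]2[C@@H]1O
F7 | step 4 | 1D-5,6-di-O-benzoyl-1,2-O-bornylidene-3,4-di-O-(4-methoxybenzyl)-myo-inositol | COc1ccc(CO[C@H]2[C@H](OC(=O)c3ccccc3)[C@@H](OC(=O)c3ccccc3)[C@@H]3OC4(CC5CCC4(C)C5(C)C)O[C@@H]3[C@@H]2OCc2ccc(OC)cc2)cc1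
F8 | step 4 | 1D-1,2-O-bornylidene-3,4-di-O-(4-methoxybenzyl)-myo-inositol | COc1ccc(CO[C@H]2[C@H](O)[C@@H](O)[C@@H]3OC4(CC5CCC4(C)C5(C)C)O[C@@H]3[C@@H]2OCc2ccc(OC)cc2)cc1
A1 | alternative 1 | cyclohexenol with free C3 hydroxyl, C2 acetate, C6/C1 acetonide and C7 benzoate | O[C@H]1C=C[C@@H]2OC(C)(C)O[C@]2(COC(=O)c3ccccc3)[C@@H]1OC(C)=O
A2 | alternative 2 | cyclohexene carboxylic acid with cis C1 and C6 4-methoxybenzyl ethers and C2, C3 methoxymethyl ethers | COCO[C@H]1C=C[C@H](OCc2ccc(OC)cc2)[C@@](OCc2ccc(OC)cc2)(C(=O)O)[C@@H]1OCOC
A3 | alternative 3 | syn-5,6-epoxy-4-hydroxy-4-[(tert-butyldimethylsilyloxy)methyl]cyclohex-2-en-1-one | C1=CC(=O)[C@@H]2O[C@@H]2[C@@]1(O)CO[Si](C)(C)C(C)(C)C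
A4 | alternative 3 | 4-hydroxy-4-[(tert-butyldimethylsilyloxy)methyl]cyclohexa-2,5-dien-1-one | O=C1C=CC(O)(CO[Si](C)(C)C(C)(C)C)C=C1
A5 | alternative 3 | cis-1-[(tert-butyldimethylsilyloxy)methyl]cyclohexa-3,5-diene-1,2-diol, configured at C1 and C6 as the target | C1=CC=C[C@H](O)[C@@]1(O)CO[Si](C)(C)C(C)(C)C
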